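**Strategy.** The isoflavone is cut at C4–C4a, the bond between the ring C carbonyl and ring A. C4a of ring A is flanked by the methoxy-bearing C5 and the O1-bearing C8a, and its competitors C6 and C8 are activated almost equally, so a bromine is put on C4a at the outset. Bromine–lithium exchange then makes C4a, and only C4a, a carbanion that acylates itself with the pendant ester, forming C4–C4a and closing ring C in one operation. The precursor is a methyl (Z)-2-aryl-3-aryloxyacrylate: ring A as a 2-bromo-3-methoxy-5-silyloxyphenyl enol ether cis to the ester, ring B as the 8-silyloxy-2,2-dimethylchromen-6-yl group on the α-carbon.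

Key step: step 10

Assumption: methyl 2-(3-bromo-4-hydroxyphenyl)acetate is taken as a catalogue compound; its bromine fixes where the ring B oxygen will stand, so no selective alkylation of a catechol and no aldehyde homologation are needed.

Step 1
Reactants: 1 methyl 2-(3-bromo-4-hydroxyphenyl)acetate; 2 3-chloro-3-methylbut-1-yne
Product: 3 methyl 2-{3-bromo-4-[(2-methylbut-3-yn-2-yl)oxy]phenyl}acetate
Conditions: DBU, CuCl2·2H2O (cat.), MeCN, 0 °C → rt
Reagents that add atoms: none
Why: Copper-catalysed O-propargylation of a phenol with a tertiary propargylic chloride, in which the acidic ortho-bromophenol is the only nucleophile and the amidine base leaves the methyl ester alone.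

Step 2
Reactants: 3 methyl 2-{3-bromo-4-[(2-methylbut-3-yn-2-yl)oxy]phenyl}acetate
Product: 6 methyl 2-(8-bromo-2,2-dimethyl-2H-chromen-6-yl)acetate, via allenylphenol 4 (not isolated), via quinone methide 5 (not isolated)
Conditions: N,N-diethylaniline, 190 °C
Reagents that add atoms: none
Why: Aromatic propargyl Claisen rearrangement to the only ortho carbon that bears hydrogen gives 4, a 1,5-hydrogen shift gives 5, and oxa-6π electrocyclisation closes the 2,2-dimethylpyran ring.

Step 3
Reactants: 6 methyl 2-(8-bromo-2,2-dimethyl-2H-chromen-6-yl)acetate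
Product: 8 methyl 2-(8-hydroxy-2,2-dimethyl-2H-chromen-6-yl)acetate, via pinacol boronate 7 (not isolated)
Conditions: B2pin2, Pd(dppf)Cl2 (cat.), KOAc, 1,4-dioxane, 90 °C; then NaBO3·4H2O, THF–H2O, rt
Reagents that add atoms: bis(pinacolato)diboron, CC1(C)OB(OC1(C)C)B1OC(C)(C)C(C)(C)O1 (boron and pinacol of 7 only); sodium perborate, [Na+].[O-]OB=O (phenol oxygen of 8)
Why: Miyaura borylation of the aryl bromide followed by oxidative hydroxylation of the C–B bond at the same carbon, with perborate mild enough to spare the methyl ester and the chromene double bond.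

Step 4
Reactants: 8 methyl 2-(8-hydroxy-2,2-dimethyl-2H-chromen-6-yl)acetate
Product: 9 methyl 2-{2,2-dimethyl-8-[(triisopropylsilyl)oxy]-2H-chromen-6-yl}acetate
Conditions: TIPSCl, imidazole, DMF, rt
Reagents that add atoms: chlorotriisopropylsilane, CC(C)[Si](Cl)(C(C)C)C(C)C
Why: Silyl ether formation at the phenol gives a group that tolerates amide bases, carbonate and alkyllithium at low temperature and that leaves with fluoride together with the ring A silyl group, so no acid is needed near the chromene at the end.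

Step 5
Reactants: 9 methyl 2-{2,2-dimethyl-8-[(triisopropylsilyl)oxy]-2H-chromen-6-yl}acetate
Product: 10 methyl (Z)-2-{2,2-dimethyl-8-[(triisopropylsilyl)oxy]-2H-chromen-6-yl}-3-hydroxyacrylate (enol form of the 2-formyl ester)
Conditions: LiN(iPr)2, THF, −78 °C; then HCO2Me, −78 → 0 °C; aq. NH4Cl
Reagents that add atoms: methyl formate, COC=O
Why: Crossed Claisen condensation (α-formylation) of the arylacetate, driven by deprotonation of the acidic product and run cold so that the released methoxide does not touch the aryl silyl ether.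

Step 6
Reactants: 10 methyl (Z)-2-{2,2-dimethyl-8-[(triisopropylsilyl)oxy]-2H-chromen-6-yl}-3-hydroxyacrylate
Product: 11 methyl (Z)-2-{2,2-dimethyl-8-[(triisopropylsilyl)oxy]-2H-chromen-6-yl}-3-(tosyloxy)acrylate
Conditions: TsCl, TMEDA, LiCl, MeCN, 0 °C
Reagents that add atoms: p-toluenesulfonyl chloride, Cc1ccc(cc1)S(Cl)(=O)=O
Why: Chelation-controlled enol tosylation of an α-formyl ester, in which lithium holds the enolate oxygen cis to the ester carbonyl, so O-sulfonylation should give the Z enol tosylate (tosyloxy cis to CO2Me).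

Step 7
Reactants: 12 5-methoxyresorcinol
Product: 13 4-bromo-5-methoxybenzene-1,3-diol
Conditions: NBS (1.0 equiv), CH2Cl2–THF, −78 °C
Reagents that add atoms: N-bromosuccinimide, BrN1C(=O)CCC1=O
Why: Electrophilic aromatic bromination, which should prefer the two equivalent carbons para to one hydroxyl and ortho to the other over C2, with one equivalent at low temperature limiting dibromination.

Step 8
Reactants: 13 4-bromo-5-methoxybenzene-1,3-diol
Product: 14 2-bromo-3-methoxy-5-[(triisopropylsilyl)oxy]phenol
Conditions: TIPSCl (1.0 equiv), imidazole, DMF, −20 → 0 °C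
Reagents that add atoms: chlorotriisopropylsilane, CC(C)[Si](Cl)(C(C)C)C(C)C
Why: Sterically controlled mono-silylation, in which the bulky chlorosilane should take the hydroxyl flanked by two hydrogens and leave the one next to bromine, which is hindered and hydrogen-bonded to the halogen.

Step 9
Reactants: 11 methyl (Z)-2-{2,2-dimethyl-8-[(triisopropylsilyl)oxy]-2H-chromen-6-yl}-3-(tosyloxy)acrylate; 14 2-bromo-3-methoxy-5-[(triisopropylsilyl)oxy]phenol
Product: 15 methyl (Z)-3-{2-bromo-3-methoxy-5-[(triisopropylsilyl)oxy]phenoxy}-2-{2,2-dimethyl-8-[(triisopropylsilyl)oxy]-2H-chromen-6-yl}acrylate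
Conditions: K2CO3, MeCN, 0 °C → rt (11 in slight excess)
Reagents that add atoms: none
Why: Nucleophilic vinylic substitution by addition–elimination, in which the tosylate should leave from the ester enolate after the least rotation and so return the Z geometry, while the slight excess of 11 leaves no free phenoxide to equilibrate the enol ether towards the E isomer, which cannot cyclise.

Step 10
Reactants: 15 methyl (Z)-3-{2-bromo-3-methoxy-5-[(triisopropylsilyl)oxy]phenoxy}-2-{2,2-dimethyl-8-[(triisopropylsilyl)oxy]-2H-chromen-6-yl}acrylate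
Product: 18 3-{2,2-dimethyl-8-[(triisopropylsilyl)oxy]-2H-chromen-6-yl}-5-methoxy-7-[(triisopropylsilyl)oxy]-4H-chromen-4-one, via aryllithium 16 (not isolated), via lithium alkoxide 17 (not isolated)
Conditions: n-BuLi (1.05 equiv, slow addition), THF, −78 °C; then aq. NH4Cl at −78 °C
Reagents that add atoms: n-butyllithium, [Li]CCCC (supplies only the lithium of 16 and 17; no atom of it remains in 18)
Why: Bromine–lithium exchange at the carbon that carries bromine between two oxygen substituents should outrun attack of n-BuLi on the donor-substituted, α-branched acrylate at −78 °C and gives aryllithium 16, metalated at the future C4a. As the aryloxy group stands cis to the ester, the carbanion adds to the ester carbonyl in a 6-exo-trig closure to give alkoxide 17, which expels lithium methoxide and so delivers the C4–C4a bond, the C4 carbonyl and ring C. The closest known reaction type is the Parham cyclisation of an ortho-bromoaryl-tethered ester to a cyclic aryl ketone. No stereocentre remains in 18; the carbinol carbon of 17 is transient and racemic. The step needs site selectivity among C4a, C6 and C8 and chemoselectivity for exchange over carbonyl or conjugate addition: the first is fixed by the position of the bromine, the second by slow addition of one equivalent at low temperature and by the speed of the intramolecular trap. Neither silyl ether is ortho to the lithiated carbon, so no silyl shift to carbon is expected, and the cold quench keeps methoxide from opening the chromone.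

Step 11
Reactants: 18 3-{2,2-dimethyl-8-[(triisopropylsilyl)oxy]-2H-chromen-6-yl}-5-methoxy-7-[(triisopropylsilyl)oxy]-4H-chromen-4-one
Product: 19 glycyrrhizaisoflavone B
Conditions: Bu4NF, AcOH, THF, 0 °C
Reagents that add atoms: none
Why: Fluoride-mediated desilylation cleaves both aryl silyl ethers in one operation, acetic acid buffering keeps the phenoxides from opening the chromone, and the C5 methyl ether and the chromene are untouched.

**Compound list**

1 | methyl 2-(3-bromo-4-hydroxyphenyl)acetate | COC(=O)Cc1ccc(O)c(Br)c1 | starting material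
2 | 3-chloro-3-methylbut-1-yne | C#CC(C)(C)Cl | starting material
3 | methyl 2-{3-bromo-4-[(2-methylbut-3-yn-2-yl)oxy]phenyl}acetate | COC(=O)Cc1ccc(OC(C)(C)C#C)c(Br)c1 | intermediate
4 | methyl 2-[3-bromo-4-hydroxy-5-(3-methylbuta-1,2-dien-1-yl)phenyl]acetate | COC(=O)Cc1cc(Br)c(O)c(C=C=C(C)C)c1 | intermediate (not isolated)
5 | methyl 2-[(3Z)-5-bromo-3-(3-methylbut-2-en-1-ylidene)-4-oxocyclohexa-1,5-dien-1-yl]acetate | O=C1/C(=C\C=C(C)C)C=C(CC(=O)OC)C=C1Br | intermediate (not isolated)
6 | methyl 2-(8-bromo-2,2-dimethyl-2H-chromen-6-yl)acetate | COC(=O)Cc1cc(Br)c2OC(C)(C)C=Cc2c1 | intermediate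
7 | methyl 2-[2,2-dimethyl-8-(4,4,5,5-tetramethyl-1,3,2-dioxaborolan-2-yl)-2H-chromen-6-yl]acetate | COC(=O)Cc1cc(B3OC(C)(C)C(C)(C)O3)c2OC(C)(C)C=Cc2c1 | intermediate (not isolated)
8 | methyl 2-(8-hydroxy-2,2-dimethyl-2H-chromen-6-yl)acetate | COC(=O)Cc1cc(O)c2OC(C)(C)C=Cc2c1 | intermediate
9 | methyl 2-{2,2-dimethyl-8-[(triisopropylsilyl)oxy]-2H-chromen-6-yl}acetate | COC(=O)Cc1cc(O[Si](C(C)C)(C(C)C)C(C)C)c2OC(C)(C)C=Cc2c1 | intermediate
10 | methyl (Z)-2-{2,2-dimethyl-8-[(triisopropylsilyl)oxy]-2H-chromen-6-yl}-3-hydroxyacrylate (enol form of the 2-formyl ester) | O/C=C(/c1cc(O[Si](C(C)C)(C(C)C)C(C)C)c2OC(C)(C)C=Cc2c1)C(=O)OC | intermediate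
11 | methyl (Z)-2-{2,2-dimethyl-8-[(triisopropylsilyl)oxy]-2H-chromen-6-yl}-3-(tosyloxy)acrylate | Cc1ccc(cc1)S(=O)(=O)O/C=C(/c1cc(O[Si](C(C)C)(C(C)C)C(C)C)c2OC(C)(C)C=Cc2c1)C(=O)OC | intermediate
12 | 5-methoxyresorcinol | COc1cc(O)cc(O)c1 | starting material
13 | 4-bromo-5-methoxybenzene-1,3-diol | COc1cc(O)cc(O)c1Br | intermediate
14 | 2-bromo-3-methoxy-5-[(triisopropylsilyl)oxy]phenol | COc1cc(O[Si](C(C)C)(C(C)C)C(C)C)cc(O)c1Br | intermediate
15 | methyl (Z)-3-{2-bromo-3-methoxy-5-[(triisopropylsilyl)oxy]phenoxy}-2-{2,2-dimethyl-8-[(triisopropylsilyl)oxy]-2H-chromen-6-yl}acrylate | COc1cc(O[Si](C(C)C)(C(C)C)C(C)C)cc(O/C=C(/c2cc(O[Si](C(C)C)(C(C)C)C(C)C)c3OC(C)(C)C=Cc3c2)C(=O)OC)c1Br | intermediate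
16 | methyl (Z)-3-{2-lithio-3-methoxy-5-[(triisopropylsilyl)oxy]phenoxy}-2-{2,2-dimethyl-8-[(triisopropylsilyl)oxy]-2H-chromen-6-yl}acrylate | COc1cc(O[Si](C(C)C)(C(C)C)C(C)C)cc(O/C=C(/c2cc(O[Si](C(C)C)(C(C)C)C(C)C)c3OC(C)(C)C=Cc3c2)C(=O)OC)c1[Li] | intermediate (not isolated)
17 | lithium 3-{2,2-dimethyl-8-[(triisopropylsilyl)oxy]-2H-chromen-6-yl}-4,5-dimethoxy-7-[(triisopropylsilyl)oxy]-4H-chromen-4-olate (racemic at C4, transient) | COc1cc(O[Si](C(C)C)(C(C)C)C(C)C)cc2OC=C(c3cc(O[Si](C(C)C)(C(C)C)C(C)C)c4OC(C)(C)C=Cc4c3)C(O[Li])(OC)c12 | intermediate (not isolated)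
18 | 3-{2,2-dimethyl-8-[(triisopropylsilyl)oxy]-2H-chromen-6-yl}-5-methoxy-7-[(triisopropylsilyl)oxy]-4H-chromen-4-one | COc1cc(O[Si](C(C)C)(C(C)C)C(C)C)cc2occ(-c3cc(O[Si](C(C)C)(C(C)C)C(C)C)c4c(c3)C=CC(C)(C)O4)c(=O)c12 | intermediate
19 | glycyrrhizaisoflavone B, 7-hydroxy-3-(8-hydroxy-2,2-dimethyl-2H-chromen-6-yl)-5-methoxy-4H-chromen-4-one | COc1cc(O)cc2occ(-c3cc(O)c4c(c3)C=CC(C)(C)O4)c(=O)c12 | target

**Step count.** Total: 11 steps. Longest linear sequence: 9 steps (steps 1–6, then 9, 10, 11); the ring A branch (steps 7, 8) joins at step 9.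

**Steps most likely to fail**

1. Step 10. What may go wrong: butyl addition to the acrylate, at the carbonyl or at the β-carbon with loss of the aryloxide, competes with halogen–metal exchange; excess base may also attack C2 of the chromone once it has formed. The fallback replaces bromine–lithium by iodine–magnesium exchange, sets out from 12 and tosylate 11, and returns at 18. Iodination of 12 with NIS (MeCN, −20 °C) should give 4-iodo-5-methoxybenzene-1,3-diol F1. Mono-silylation as in step 8 should give 2-iodo-3-methoxy-5-[(triisopropylsilyl)oxy]phenol F2. Substitution on 11 as in step 9 should give methyl (Z)-3-{2-iodo-3-methoxy-5-[(triisopropylsilyl)oxy]phenoxy}-2-{2,2-dimethyl-8-[(triisopropylsilyl)oxy]-2H-chromen-6-yl}acrylate F3. Exchange with iPrMgCl·LiCl (THF, −40 °C), a reagent that leaves esters alone at that temperature, should give the arylmagnesium chloride of F3, methyl (Z)-3-{2-(chloromagnesio)-3-methoxy-5-[(triisopropylsilyl)oxy]phenoxy}-2-{2,2-dimethyl-8-[(triisopropylsilyl)oxy]-2H-chromen-6-yl}acrylate F4, which on warming to 0 °C should acylate itself in the same 6-exo-trig mode to give 18.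

2. Step 9. What may go wrong: the enol ether geometry drifts towards the E isomer through reversible addition of phenoxide to the product, so that the ester ends up out of reach of C4a. The fallback accepts the loss of geometry and restores it photochemically; it sets out from 11 and 14 and returns at 15. The substitution is driven to completion without regard to geometry (K2CO3, DMF, 50 °C), which should give mainly methyl (E)-3-{2-bromo-3-methoxy-5-[(triisopropylsilyl)oxy]phenoxy}-2-{2,2-dimethyl-8-[(triisopropylsilyl)oxy]-2H-chromen-6-yl}acrylate F5. Irradiation at 365 nm in MeCN with thioxanthone as triplet sensitiser should take F5 to a photostationary E/Z mixture, from which 15 is separated by chromatography while F5 is returned to the lamp.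

3. Step 8. What may go wrong: silylation at the hydroxyl next to bromine, or at both hydroxyls, instead of at the unhindered one. The fallback reverses the order of silylation and bromination; it sets out from 12, bypasses 13, and returns at 14. Mono-silylation of the symmetric diol 12 (TIPSCl 0.9 equiv, imidazole, DMF), where the two hydroxyls are equivalent and diol and bis-ether can be recycled, should give 3-methoxy-5-[(triisopropylsilyl)oxy]phenol F6. Amine-mediated ortho-bromination of the free phenol (NBS, iPr2NH cat., CH2Cl2, 0 °C) should then go to the ortho carbon next to the small methoxy group, not the one next to the bulky silyloxy group, and give 14.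

**Further compounds**

F1 | step 10 | 4-iodo-5-methoxybenzene-1,3-diol | COc1cc(O)cc(O)c1I
F2 | step 10 | 2-iodo-3-methoxy-5-[(triisopropylsilyl)oxy]phenol | COc1cc(O[Si](C(C)C)(C(C)C)C(C)C)cc(O)c1I
F3 | step 10 | methyl (Z)-3-{2-iodo-3-methoxy-5-[(triisopropylsilyl)oxy]phenoxy}-2-{2,2-dimethyl-8-[(triisopropylsilyl)oxy]-2H-chromen-6-yl}acrylate | COc1cc(O[Si](C(C)C)(C(C)C)C(C)C)cc(O/C=C(/c2cc(O[Si](C(C)C)(C(C)C)C(C)C)c3OC(C)(C)C=Cc3c2)C(=O)OC)c1I
F4 | step 10 | methyl (Z)-3-{2-(chloromagnesio)-3-methoxy-5-[(triisopropylsilyl)oxy]phenoxy}-2-{2,2-dimethyl-8-[(triisopropylsilyl)oxy]-2H-chromen-6-yl}acrylate | COc1cc(O[Si](C(C)C)(C(C)C)C(C)C)cc(O/C=C(/c2cc(O[Si](C(C)C)(C(C)C)C(C)C)c3OC(C)(C)C=Cc3c2)C(=O)OC)c1[Mg]Cl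
F5 | step 9 | methyl (E)-3-{2-bromo-3-methoxy-5-[(triisopropylsilyl)oxy]phenoxy}-2-{2,2-dimethyl-8-[(triisopropylsilyl)oxy]-2H-chromen-6-yl}acrylate | COc1cc(O[Si](C(C)C)(C(C)C)C(C)C)cc(O/C=C(\c2cc(O[Si](C(C)C)(C(C)C)C(C)C)c3OC(C)(C)C=Cc3c2)C(=O)OC)c1Br
F6 | step 8 | 3-methoxy-5-[(triisopropylsilyl)oxy]phenol | COc1cc(O)cc(O[Si](C(C)C)(C(C)C)C(C)C)c1
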